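## Retrosynthetic overview

1. The target comes from a protected 2-aryl-3-(silyloxymethyl)-4-[aryl(hydroxy)methyl]oxolane by oxidation of the side-chain carbinol, desilylation and hydrogenolysis of two aryl benzyl ethers.
2. The oxolane ring is closed last, by O1–C5 Williamson etherification (5-exo-tet) of a triol made by hydride opening of an α-(hydroxybenzyl)-γ-butyrolactone.
3. The C4–C7' bond comes from a trans-selective aldol of a trans-β-(silyloxymethyl)-γ-aryl-γ-butyrolactone with O-benzylisovanillin.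
4. That lactone comes from a trans-paraconic acid, itself from a syn β-hydroxy diester in which C2 and C3 are both set by a ketoreductase-catalysed dynamic kinetic resolution of a racemic dimethyl 2-aroylsuccinate.
5. Ring order: γ-lactone first (the same five atoms as the final ring), opened by hydride, then the oxolane; no other ring is made.

Assumptions: ring positions are called O1, C2 (aryl), C3 (CH2O), C4 (acyl) and C5, with C7' the exocyclic carbon on C4; the ketoreductase is the member of a commercial screening panel that gives the syn-(S,S) alcohol; salts of numbered compounds (enolates, alkoxides, carboxylates) are not numbered separately.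

## Route

Step 1
Reactants: 1 1-(3-hydroxy-4-methoxyphenyl)ethan-1-one
Product: 2 1-[3-(benzyloxy)-4-methoxyphenyl]ethan-1-one
Conditions: BnBr (1.1 equiv), K2CO3, DMF, 60 °C
Reagents that add atoms: benzyl bromide, BrCc1ccccc1
Why: Williamson ether synthesis on the phenoxide installs a benzyl ether that survives every basic, hydridic and enzymatic step that follows.

Step 2
Reactants: 2 1-[3-(benzyloxy)-4-methoxyphenyl]ethan-1-one; 3 dimethyl carbonate
Product: 4 methyl 3-[3-(benzyloxy)-4-methoxyphenyl]-3-oxopropanoate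
Conditions: NaH (2.5 equiv), THF, reflux; then 1 M HCl
Reagents that add atoms: none
Why: Crossed Claisen condensation of the ketone enolate with the non-enolisable carbonate is driven to completion by formation of the stabilised β-keto ester enolate.

Step 3
Reactants: 4 methyl 3-[3-(benzyloxy)-4-methoxyphenyl]-3-oxopropanoate; 5 methyl bromoacetate
Product: 6 dimethyl 2-[3-(benzyloxy)-4-methoxybenzoyl]butanedioate (racemic)
Conditions: K2CO3 (1.2 equiv), acetone, 50 °C
Reagents that add atoms: none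
Why: SN2 C-alkylation of the soft β-keto ester enolate with one equivalent of the α-halo ester gives the 2-aroylsuccinate, whose new centre is racemic and deliberately labile.

Step 4
Reactants: 6 dimethyl 2-[3-(benzyloxy)-4-methoxybenzoyl]butanedioate
Product: 7 dimethyl (2S)-2-{(S)-[3-(benzyloxy)-4-methoxyphenyl](hydroxy)methyl}butanedioate
Conditions: ketoreductase (KRED, NADPH-dependent alcohol dehydrogenase), NADP+ (cat.), i-PrOH (15% v/v), potassium phosphate buffer (0.1 M, pH 7.0), DMSO (10% v/v), 30 °C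
Reagents that add atoms: none
Why: Ketoreductase-catalysed asymmetric reduction run as a dynamic kinetic resolution: the α-centre epimerises quickly through the enol at pH 7 while the enzyme reduces only the (S)-ketone from one carbonyl face, so the carbinol centre (C2, S) and C3 are both set by the catalyst in the syn relationship that becomes 2,3-trans in the ring.

Step 5
Reactants: 7 dimethyl (2S)-2-{(S)-[3-(benzyloxy)-4-methoxyphenyl](hydroxy)methyl}butanedioate
Product: 9 (2S,3S)-2-[3-(benzyloxy)-4-methoxyphenyl]-5-oxooxolane-3-carboxylic acid, via hydroxy diacid 8 (not isolated)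
Conditions: LiOH·H2O (3 equiv), THF/H2O (3:1), 0 °C to rt; then 2 M HCl to pH 1, rt
Reagents that add atoms: lithium hydroxide, [Li+].[OH-]
Why: Saponification of both esters followed by acid-promoted γ-lactonisation of the γ-hydroxy acid gives the trans-paraconic acid and leaves one free carboxyl to be told apart from the lactone, with neither stereocentre touched.

Step 6
Reactants: 9 (2S,3S)-2-[3-(benzyloxy)-4-methoxyphenyl]-5-oxooxolane-3-carboxylic acid
Product: 10 (4R,5S)-5-[3-(benzyloxy)-4-methoxyphenyl]-4-(hydroxymethyl)oxolan-2-one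
Conditions: BH3·SMe2 (1.5 equiv), THF, 0 °C to rt; then MeOH
Reagents that add atoms: none
Why: Chemoselective borane reduction of the carboxylic acid (through its acyloxyborane) proceeds faster than reduction of the lactone, giving the primary alcohol.

Step 7
Reactants: 10 (4R,5S)-5-[3-(benzyloxy)-4-methoxyphenyl]-4-(hydroxymethyl)oxolan-2-one
Product: 11 (4R,5S)-5-[3-(benzyloxy)-4-methoxyphenyl]-4-{[(tert-butyldiphenylsilyl)oxy]methyl}oxolan-2-one
Conditions: TBDPSCl (1.1 equiv), imidazole (2 equiv), CH2Cl2, 0 °C to rt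
Reagents that add atoms: tert-butyl(chloro)diphenylsilane, CC(C)(C)[Si](Cl)(c1ccccc1)c1ccccc1
Why: Silylation of the primary alcohol blocks translactonisation and gives a bulky C3 substituent that later directs the aldol.

Step 8
Reactants: 11 (4R,5S)-5-[3-(benzyloxy)-4-methoxyphenyl]-4-{[(tert-butyldiphenylsilyl)oxy]methyl}oxolan-2-one; 12 3-(benzyloxy)-4-methoxybenzaldehyde
Product: 13 (3R,4R,5S)-5-[3-(benzyloxy)-4-methoxyphenyl]-3-{[3-(benzyloxy)-4-methoxyphenyl](hydroxy)methyl}-4-{[(tert-butyldiphenylsilyl)oxy]methyl}oxolan-2-one (both C7' epimers)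
Conditions: LiN(SiMe3)2 (1.1 equiv), THF, −78 °C; then 12, −78 °C; AcOH, −78 °C
Reagents that add atoms: none
Why: Aldol addition of the lactone lithium enolate occurs on the face anti to the adjacent C3 silyloxymethyl group, setting C4 trans to C3, while the unselective C7' carbinol is erased later by oxidation.

Step 9
Reactants: 13 (3R,4R,5S)-5-[3-(benzyloxy)-4-methoxyphenyl]-3-{[3-(benzyloxy)-4-methoxyphenyl](hydroxy)methyl}-4-{[(tert-butyldiphenylsilyl)oxy]methyl}oxolan-2-one
Product: 14 (1S,2R,3S)-1,4-bis[3-(benzyloxy)-4-methoxyphenyl]-2-{[(tert-butyldiphenylsilyl)oxy]methyl}-3-(hydroxymethyl)butane-1,4-diol (both C4 carbinol epimers)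
Conditions: LiBH4 (3 equiv), THF, 0 °C to rt; then H2O
Reagents that add atoms: none
Why: Lithium borohydride reduces the lactone to the 1,4-diol without touching silyl or benzyl ethers, and no stereocentre is involved because C5 becomes CH2OH while the former ring oxygen stays on C2.

Step 10
Reactants: 14 (1S,2R,3S)-1,4-bis[3-(benzyloxy)-4-methoxyphenyl]-2-{[(tert-butyldiphenylsilyl)oxy]methyl}-3-(hydroxymethyl)butane-1,4-diol
Product: 16 (RS)-[3-(benzyloxy)-4-methoxyphenyl][(3S,4R,5S)-5-[3-(benzyloxy)-4-methoxyphenyl]-4-{[(tert-butyldiphenylsilyl)oxy]methyl}oxolan-3-yl]methanol, via monotosylate 15 (not isolated)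
Conditions: TsCl (1.1 equiv), pyridine, CH2Cl2, 0 °C to rt; then NaH (2.5 equiv), THF, 0 °C
Reagents that add atoms: p-toluenesulfonyl chloride, Cc1ccc(cc1)S(=O)(=O)Cl
Why: Selective sulfonylation of the only primary hydroxyl followed by intramolecular Williamson etherification (5-exo-tet) by the C2 alkoxide forms the O1–C5 bond at a non-stereogenic carbon, so C2, C3 and C4 are retained, and the competing 4-exo closure from the C7' oxygen is far slower.

Step 11
Reactants: 16 (RS)-[3-(benzyloxy)-4-methoxyphenyl][(3S,4R,5S)-5-[3-(benzyloxy)-4-methoxyphenyl]-4-{[(tert-butyldiphenylsilyl)oxy]methyl}oxolan-3-yl]methanol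
Product: 17 [3-(benzyloxy)-4-methoxyphenyl][(3S,4R,5S)-5-[3-(benzyloxy)-4-methoxyphenyl]-4-{[(tert-butyldiphenylsilyl)oxy]methyl}oxolan-3-yl]methanone
Conditions: Dess–Martin periodinane (1.3 equiv), CH2Cl2, 0 °C to rt
Reagents that add atoms: none
Why: Dess–Martin oxidation of the only free alcohol converges both C7' epimers on one aryl ketone, and the now enolisable C4 already sits in the thermodynamically preferred all-trans arrangement.

Step 12
Reactants: 17 [3-(benzyloxy)-4-methoxyphenyl][(3S,4R,5S)-5-[3-(benzyloxy)-4-methoxyphenyl]-4-{[(tert-butyldiphenylsilyl)oxy]methyl}oxolan-3-yl]methanone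
Product: 18 [3-(benzyloxy)-4-methoxyphenyl][(3S,4R,5S)-5-[3-(benzyloxy)-4-methoxyphenyl]-4-(hydroxymethyl)oxolan-3-yl]methanone
Conditions: Bu4NF (1.5 equiv), AcOH (1.5 equiv), THF, 0 °C to rt
Reagents that add atoms: none
Why: Fluoride cleavage of the silyl ether is buffered with acetic acid so that the β-alkoxy ketone never meets a free alkoxide, which avoids retro-oxa-Michael ring opening.

Step 13
Reactants: 18 [3-(benzyloxy)-4-methoxyphenyl][(3S,4R,5S)-5-[3-(benzyloxy)-4-methoxyphenyl]-4-(hydroxymethyl)oxolan-3-yl]methanone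
Product: 19 (3-hydroxy-4-methoxyphenyl)[(3S,4R,5S)-5-(3-hydroxy-4-methoxyphenyl)-4-(hydroxymethyl)oxolan-3-yl]methanone
Conditions: H2 (1 atm), 10% Pd/C, EtOAc, rt, stopped when 18 is consumed
Reagents that add atoms: none
Why: Catalytic hydrogenolysis cleaves the two aryl benzyl ethers, which under neutral conditions at 1 atm react much faster than the electron-rich aryl ketone is reduced or the cyclic benzylic ether is opened, releasing the target with C2, C3 and C4 unchanged.

## Compound list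

1 | 1-(3-hydroxy-4-methoxyphenyl)ethan-1-one | CC(=O)c1ccc(OC)c(O)c1 | starting material
2 | 1-[3-(benzyloxy)-4-methoxyphenyl]ethan-1-one | CC(=O)c1ccc(OC)c(OCc2ccccc2)c1 | intermediate
3 | dimethyl carbonate | COC(=O)OC | starting material
4 | methyl 3-[3-(benzyloxy)-4-methoxyphenyl]-3-oxopropanoate | COC(=O)CC(=O)c1ccc(OC)c(OCc2ccccc2)c1 | intermediate
5 | methyl bromoacetate | COC(=O)CBr | starting material
6 | dimethyl 2-[3-(benzyloxy)-4-methoxybenzoyl]butanedioate (racemic) | COC(=O)CC(C(=O)OC)C(=O)c1ccc(OC)c(OCc2ccccc2)c1 | intermediate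
7 | dimethyl (2S)-2-{(S)-[3-(benzyloxy)-4-methoxyphenyl](hydroxy)methyl}butanedioate | O[C@H](c1ccc(OC)c(OCc2ccccc2)c1)[C@H](CC(=O)OC)C(=O)OC | intermediate
8 | (2S)-2-{(S)-[3-(benzyloxy)-4-methoxyphenyl](hydroxy)methyl}butanedioic acid | O[C@H](c1ccc(OC)c(OCc2ccccc2)c1)[C@H](CC(=O)O)C(=O)O | intermediate
9 | (2S,3S)-2-[3-(benzyloxy)-4-methoxyphenyl]-5-oxooxolane-3-carboxylic acid | C1C(=O)O[C@H](c2ccc(OC)c(OCc3ccccc3)c2)[C@H]1C(=O)O | intermediate
10 | (4R,5S)-5-[3-(benzyloxy)-4-methoxyphenyl]-4-(hydroxymethyl)oxolan-2-one | C1C(=O)O[C@H](c2ccc(OC)c(OCc3ccccc3)c2)[C@H]1CO | intermediate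
11 | (4R,5S)-5-[3-(benzyloxy)-4-methoxyphenyl]-4-{[(tert-butyldiphenylsilyl)oxy]methyl}oxolan-2-one | C1C(=O)O[C@H](c2ccc(OC)c(OCc3ccccc3)c2)[C@H]1CO[Si](c1ccccc1)(c1ccccc1)C(C)(C)C | intermediate
12 | 3-(benzyloxy)-4-methoxybenzaldehyde | O=Cc1ccc(OC)c(OCc2ccccc2)c1 | starting material
13 | (3R,4R,5S)-5-[3-(benzyloxy)-4-methoxyphenyl]-3-{[3-(benzyloxy)-4-methoxyphenyl](hydroxy)methyl}-4-{[(tert-butyldiphenylsilyl)oxy]methyl}oxolan-2-one (C7' epimers) | OC(c1ccc(OC)c(OCc2ccccc2)c1)[C@@H]1C(=O)O[C@H](c2ccc(OC)c(OCc3ccccc3)c2)[C@H]1CO[Si](c1ccccc1)(c1ccccc1)C(C)(C)C | intermediate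
14 | (1S,2R,3S)-1,4-bis[3-(benzyloxy)-4-methoxyphenyl]-2-{[(tert-butyldiphenylsilyl)oxy]methyl}-3-(hydroxymethyl)butane-1,4-diol (C4 carbinol epimers) | OC(c1ccc(OC)c(OCc2ccccc2)c1)[C@H](CO)[C@H](CO[Si](c1ccccc1)(c1ccccc1)C(C)(C)C)[C@H](O)c1ccc(OC)c(OCc2ccccc2)c1 | intermediate
15 | primary mono-4-methylbenzenesulfonate of 14 (tosylate on the CH2OH at C3 of the butane chain) | OC(c1ccc(OC)c(OCc2ccccc2)c1)[C@H](COS(=O)(=O)c1ccc(C)cc1)[C@H](CO[Si](c1ccccc1)(c1ccccc1)C(C)(C)C)[C@H](O)c1ccc(OC)c(OCc2ccccc2)c1 | intermediate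
16 | (RS)-[3-(benzyloxy)-4-methoxyphenyl][(3S,4R,5S)-5-[3-(benzyloxy)-4-methoxyphenyl]-4-{[(tert-butyldiphenylsilyl)oxy]methyl}oxolan-3-yl]methanol | OC(c1ccc(OC)c(OCc2ccccc2)c1)[C@@H]1CO[C@H](c2ccc(OC)c(OCc3ccccc3)c2)[C@H]1CO[Si](c1ccccc1)(c1ccccc1)C(C)(C)C | intermediate
17 | [3-(benzyloxy)-4-methoxyphenyl][(3S,4R,5S)-5-[3-(benzyloxy)-4-methoxyphenyl]-4-{[(tert-butyldiphenylsilyl)oxy]methyl}oxolan-3-yl]methanone | O=C(c1ccc(OC)c(OCc2ccccc2)c1)[C@@H]1CO[C@H](c2ccc(OC)c(OCc3ccccc3)c2)[C@H]1CO[Si](c1ccccc1)(c1ccccc1)C(C)(C)C | intermediate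
18 | [3-(benzyloxy)-4-methoxyphenyl][(3S,4R,5S)-5-[3-(benzyloxy)-4-methoxyphenyl]-4-(hydroxymethyl)oxolan-3-yl]methanone | O=C(c1ccc(OC)c(OCc2ccccc2)c1)[C@@H]1CO[C@H](c2ccc(OC)c(OCc3ccccc3)c2)[C@H]1CO | intermediate
19 | (3-hydroxy-4-methoxyphenyl)[(3S,4R,5S)-5-(3-hydroxy-4-methoxyphenyl)-4-(hydroxymethyl)oxolan-3-yl]methanone | COc1ccc(C(=O)[C@@H]2CO[C@H](c3ccc(OC)c(O)c3)[C@H]2CO)cc1O | target

## Step count and risks

Total step count: 13. Longest linear sequence: 13 steps (1 to 19); aldehyde 12 is used as purchased.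

**Step 4 (enzymatic dynamic kinetic resolution).** The enzyme may show low activity on this doubly branched aryl ketone or give the anti alcohol. The fallback sets out from 12 and comes back to the route at 11.
- Iridium-catalysed anti-selective carbonyl (hydroxymethyl)allylation of 12 with 4,7-dihydro-1,3-dioxepin-2-one sets C2 and C3 in one C–C bond-forming step. Conditions: [Ir(cod)Cl]2, a SEGPHOS-type chiral bisphosphine of the hand that gives the (1S,2R) product, 4-cyano-3-nitrobenzoic acid, Cs2CO3, i-PrOH, THF, 90 °C. The product is (1S,2R)-1-[3-(benzyloxy)-4-methoxyphenyl]-2-ethenylpropane-1,3-diol F1.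
- TBDPSCl and imidazole at the primary hydroxyl give (1S,2R)-1-[3-(benzyloxy)-4-methoxyphenyl]-2-{[(tert-butyldiphenylsilyl)oxy]methyl}but-3-en-1-ol F2.
- Hydroboration–oxidation of the vinyl group (9-BBN, THF, then NaOH, H2O2) gives (1S,2R)-1-[3-(benzyloxy)-4-methoxyphenyl]-2-{[(tert-butyldiphenylsilyl)oxy]methyl}butane-1,4-diol F3.
- TEMPO (cat.) with PhI(OAc)2 in CH2Cl2 oxidises the primary alcohol through the lactol to lactone 11.

**Step 8 (aldol).** Addition to an electron-rich aldehyde is reversible and may stall or revert on work-up. The fallback sets out from 11 and comes back at 13.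
- Irreversible C-acylation of the enolate of 11 (LiN(SiMe3)2, 2.2 equiv, THF, −78 °C) with purchased 3-(benzyloxy)-4-methoxybenzoyl chloride gives (3R,4R,5S)-3-[3-(benzyloxy)-4-methoxybenzoyl]-5-[3-(benzyloxy)-4-methoxyphenyl]-4-{[(tert-butyldiphenylsilyl)oxy]methyl}oxolan-2-one F4. Its acidic C4 settles trans to C3.
- NaBH4 in MeOH/THF at −20 °C reduces only the ketone and gives 13.

**Step 10 (ring closure on the unprotected triol).** Risks are sulfonylation or ionisation of the benzylic alcohols, or Grob-type fragmentation through the C7' alkoxide. The fallback sets out from 13 and comes back at 16.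
- Et3SiCl and imidazole in DMF cap the C7' hydroxyl, giving the C7'-O-triethylsilyl ether of 13 F5.
- LiBH4 in THF gives the C7'-O-triethylsilyl ether of 14 F6, a diol with one primary and one secondary hydroxyl.
- TsCl and pyridine give the C7'-O-triethylsilyl ether of 15 F7, which is not isolated.
- NaH in THF closes it to the C7'-O-triethylsilyl ether of 16 F8.
- HF·pyridine in pyridine/THF at 0 °C removes the triethylsilyl group in the presence of the tert-butyldiphenylsilyl ether and returns 16.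

## Further compounds

F1 | step 4 | (1S,2R)-1-[3-(benzyloxy)-4-methoxyphenyl]-2-ethenylpropane-1,3-diol | O[C@H](c1ccc(OC)c(OCc2ccccc2)c1)[C@H](C=C)CO
F2 | step 4 | (1S,2R)-1-[3-(benzyloxy)-4-methoxyphenyl]-2-{[(tert-butyldiphenylsilyl)oxy]methyl}but-3-en-1-ol | O[C@H](c1ccc(OC)c(OCc2ccccc2)c1)[C@H](C=C)CO[Si](c1ccccc1)(c1ccccc1)C(C)(C)C
F3 | step 4 | (1S,2R)-1-[3-(benzyloxy)-4-methoxyphenyl]-2-{[(tert-butyldiphenylsilyl)oxy]methyl}butane-1,4-diol | O[C@H](c1ccc(OC)c(OCc2ccccc2)c1)[C@H](CCO)CO[Si](c1ccccc1)(c1ccccc1)C(C)(C)C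
F4 | step 8 | (3R,4R,5S)-3-[3-(benzyloxy)-4-methoxybenzoyl]-5-[3-(benzyloxy)-4-methoxyphenyl]-4-{[(tert-butyldiphenylsilyl)oxy]methyl}oxolan-2-one | O=C(c1ccc(OC)c(OCc2ccccc2)c1)[C@@H]1C(=O)O[C@H](c2ccc(OC)c(OCc3ccccc3)c2)[C@H]1CO[Si](c1ccccc1)(c1ccccc1)C(C)(C)C
F5 | step 10 | C7'-O-triethylsilyl ether of 13 | CC[Si](CC)(CC)OC(c1ccc(OC)c(OCc2ccccc2)c1)[C@@H]1C(=O)O[C@H](c2ccc(OC)c(OCc3ccccc3)c2)[C@H]1CO[Si](c1ccccc1)(c1ccccc1)C(C)(C)C
F6 | step 10 | C7'-O-triethylsilyl ether of 14 | CC[Si](CC)(CC)OC(c1ccc(OC)c(OCc2ccccc2)c1)[C@H](CO)[C@H](CO[Si](c1ccccc1)(c1ccccc1)C(C)(C)C)[C@H](O)c1ccc(OC)c(OCc2ccccc2)c1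
F7 | step 10 | C7'-O-triethylsilyl ether of 15 | CC[Si](CC)(CC)OC(c1ccc(OC)c(OCc2ccccc2)c1)[C@H](COS(=O)(=O)c1ccc(C)cc1)[C@H](CO[Si](c1ccccc1)(c1ccccc1)C(C)(C)C)[C@H](O)c1ccc(OC)c(OCc2ccccc2)c1
F8 | step 10 | C7'-O-triethylsilyl ether of 16 | CC[Si](CC)(CC)OC(c1ccc(OC)c(OCc2ccccc2)c1)[C@@H]1CO[C@H](c2ccc(OC)c(OCc3ccccc3)c2)[C@H]1CO[Si](c1ccccc1)(c1ccccc1)C(C)(C)C
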